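The route rests on cutting the C4–C4a bond of the upper flavan. Upper C4 carries ring A, C8 of ring D of the epigallocatechin unit and C3, so it is planned as the ring-D-bound carbon of an alkyne. In one gold-catalysed operation ring A of an enantiopure aryl propargyl ether adds across that alkyne, forming C4–C4a and closing ring C as a 4-aryl-2H-chromene while the preset C2 centre stays intact; hydrogenation later relays C2 to C4. The precursor is the 3-benzyloxyphenyl ether of a 1-aryl-3-(hexa-O-benzylepigallocatechin-8-yl)propynol; its ring B phenol is carried as a benzyl carbonate, not a benzyl ether, so that the benzylic C2–O bond is less prone to ionise.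

Key step: step 9

Ring labels: A, B and C are the benzo ring, the 2-aryl ring and the pyran ring of the upper flavan; D is the phloroglucinol ring of the epigallocatechin unit, attached through its C8. The epigallocatechin centres are 2R,3R throughout.

Assumption (chemistry): (R,R)-ProPhenol is taken to be the ligand antipode that sends the alkynylzinc to the Re face of aldehyde 9. If MTPA ester analysis of 10 from a first run shows the opposite sense, the (S,S) ligand is used with nothing else changed.

Step 1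
Reactants: 1 (−)-epigallocatechin
Product: 2 5,7,3',4',5'-penta-O-benzyl-(−)-epigallocatechin
Conditions: BnBr (5.5 equiv), K2CO3, DMF, 0 °C to rt, N2
Reagents that add atoms: benzyl bromide, BrCc1ccccc1
Why: Williamson O-alkylation in which carbonate deprotonates only the five phenols, so the secondary 3-OH stays free and the mild base at or below room temperature leaves the 2R,3R centres untouched.

Step 2
Reactants: 2 5,7,3',4',5'-penta-O-benzyl-(−)-epigallocatechin
Product: 3 8-bromo-5,7,3',4',5'-penta-O-benzyl-(−)-epigallocatechin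
Conditions: NBS (1.0 equiv), CH2Cl2, −78 °C to rt
Reagents that add atoms: N-bromosuccinimide, O=C1CCC(=O)N1Br
Why: Electrophilic aromatic bromination of the phloroglucinol-type ring D, for which 5,7-di-O-benzylflavan-3-ols show a known preference for C8 over C6, while the pyrogallol ring is less activated and should not compete with one equivalent at low temperature.

Step 3
Reactants: 3 8-bromo-5,7,3',4',5'-penta-O-benzyl-(−)-epigallocatechin
Product: 4 8-bromo-3,5,7,3',4',5'-hexa-O-benzyl-(−)-epigallocatechin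
Conditions: NaH, BnBr, DMF, 0 °C to rt
Reagents that add atoms: benzyl bromide, BrCc1ccccc1
Why: Williamson etherification of the sodium alkoxide of the 3-OH, in which no stereocentre takes part and the aryl bromide is inert.

Step 4
Reactants: 4 8-bromo-3,5,7,3',4',5'-hexa-O-benzyl-(−)-epigallocatechin
Product: 6 3,5,7,3',4',5'-hexa-O-benzyl-(−)-epigallocatechin-8-carbaldehyde, via 8-lithio-hexa-O-benzylepigallocatechin 5 (not isolated)
Conditions: n-BuLi, THF, −78 °C; DMF, −78 to 0 °C; H2O
Reagents that add atoms: N,N-dimethylformamide, CN(C)C=O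
Why: Bromine–lithium exchange gives an aryllithium flanked by two ether oxygens, which DMF formylates (Bouveault aldehyde synthesis), and at −78 °C exchange is far faster than metalation of the benzyl ethers.

Step 5
Reactants: 6 3,5,7,3',4',5'-hexa-O-benzyl-(−)-epigallocatechin-8-carbaldehyde
Product: 7 8-ethynyl-3,5,7,3',4',5'-hexa-O-benzyl-(−)-epigallocatechin
Conditions: dimethyl (1-diazo-2-oxopropyl)phosphonate, K2CO3, MeOH–THF, 0 °C to rt
Reagents that add atoms: dimethyl (1-diazo-2-oxopropyl)phosphonate (Ohira–Bestmann reagent), COP(=O)(OC)C(=[N+]=[N-])C(C)=O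
Why: Seyferth–Gilbert homologation in which the diazophosphonate anion released by methanolysis adds to the non-enolisable aldehyde and loss of phosphate and N2 with 1,2-hydride shift gives the terminal alkyne, under conditions that leave the ethers and stereocentres alone.

Step 6
Reactants: 8 4-hydroxybenzaldehyde
Product: 9 benzyl 4-formylphenyl carbonate
Conditions: CbzCl, Et3N, CH2Cl2, 0 °C
Reagents that add atoms: benzyl chloroformate, O=C(Cl)OCc1ccccc1
Why: O-acylation of the phenol by the chloroformate gives the aryl benzyl carbonate, an electron-poor mask that the final hydrogenolysis removes, and the aldehyde is not affected.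

Step 7
Reactants: 7 8-ethynyl-3,5,7,3',4',5'-hexa-O-benzyl-(−)-epigallocatechin; 9 benzyl 4-formylphenyl carbonate (1.5 equiv)
Product: 10 benzyl 4-[(1S)-1-hydroxy-3-(3,5,7,3',4',5'-hexa-O-benzylepigallocatechin-8-yl)prop-2-yn-1-yl]phenyl carbonate
Conditions: Me2Zn (3 equiv), (R,R)-ProPhenol [2,6-bis{[(R)-2-(hydroxydiphenylmethyl)pyrrolidin-1-yl]methyl}-4-methylphenol] (20 mol %), Ph3P=O (40 mol %), toluene, 0 to 4 °C
Reagents that add atoms: none
Why: Zinc–ProPhenol-catalysed asymmetric alkynylation, in which a ligand-bound dinuclear zinc alkynylide adds to the Re face of the aryl aldehyde and so sets the 1S carbinol under catalyst control, a reaction class established for aryl aldehydes with aryl acetylenes whose organozinc species should not attack the carbonate.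

Step 8
Reactants: 10 benzyl 4-[(1S)-1-hydroxy-3-(3,5,7,3',4',5'-hexa-O-benzylepigallocatechin-8-yl)prop-2-yn-1-yl]phenyl carbonate; 11 3-benzyloxyphenol
Product: 12 benzyl 4-[(1R)-1-(3-benzyloxyphenoxy)-3-(3,5,7,3',4',5'-hexa-O-benzylepigallocatechin-8-yl)prop-2-yn-1-yl]phenyl carbonate
Conditions: PPh3, DIAD, toluene, −20 to 0 °C
Reagents that add atoms: none
Why: Mitsunobu etherification in which the phenol displaces the alkoxyphosphonium group with inversion (1S to 1R), while the carbonate on ring B and the cold, non-polar medium disfavour ionisation of the benzylic, propargylic centre before displacement.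

Step 9
Reactants: 12 benzyl 4-[(1R)-1-(3-benzyloxyphenoxy)-3-(3,5,7,3',4',5'-hexa-O-benzylepigallocatechin-8-yl)prop-2-yn-1-yl]phenyl carbonate
Product: 13 benzyl 4-[(2S)-7-benzyloxy-4-(3,5,7,3',4',5'-hexa-O-benzylepigallocatechin-8-yl)-2H-chromen-2-yl]phenyl carbonate
Conditions: Ph3PAuNTf2 (5 mol %), CH2Cl2, 0 °C to rt, dark
Reagents that add atoms: none
Why: The cationic monovalent gold centre binds the alkyne, which the three oxygen donors of ring D polarise so that positive charge builds at the carbon bonded to C8 of ring D (the future C4); the ring A carbon para to the benzyloxy group and ortho to the ether oxygen attacks that carbon anti to gold in a Friedel–Crafts manner, and rearomatisation with protodeauration releases the 2H-chromene and the catalyst. The closest known reaction type is the gold- or platinum-catalysed intramolecular hydroarylation of aryl propargyl ethers to 2H-chromenes. Ring C closes in the 6-endo-dig mode, favoured over 5-exo-dig by the alkyne polarisation and by the geometry of the O–C–C≡C tether. No stereocentre is formed; C2 is a spectator, and its C–O bond is kept from ionising or rearranging by the electron-poor carbonate on ring B and the neutral, ambient conditions. The site selectivity needed on ring A is secured because the alternative carbon lies between two oxygen substituents and attack there would force ring D into a peri clash with a C5 benzyloxy group.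

Step 10
Reactants: 13 benzyl 4-[(2S)-7-benzyloxy-4-(3,5,7,3',4',5'-hexa-O-benzylepigallocatechin-8-yl)-2H-chromen-2-yl]phenyl carbonate
Product: 14 (2S,4S)-7,4'-dihydroxyflavan-(4→8)-(−)-epigallocatechin (2,4-cis upper unit)
Conditions: H2 (3 atm), Pd(OH)2/C, THF–MeOH, rt
Reagents that add atoms: none
Why: Heterogeneous hydrogenation and hydrogenolysis in one operation, in which hydrogen reaches C3=C4 from the face opposite ring B at C2 so that H4 ends cis to H2 (2,4-cis, 4S) while the seven benzyl ethers and the benzyl carbonate are cleaved, the latter with loss of CO2; C2 controls the face whichever event comes first.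

Compound list
1 | (−)-epigallocatechin, (2R,3R)-2-(3,4,5-trihydroxyphenyl)chromane-3,5,7-triol | Oc1cc(O)c2c(c1)O[C@H](c1cc(O)c(O)c(O)c1)[C@H](O)C2 | starting material
2 | 5,7,3',4',5'-penta-O-benzyl-(−)-epigallocatechin, (2R,3R)-5,7-bis(benzyloxy)-2-[3,4,5-tris(benzyloxy)phenyl]chroman-3-ol | C(c1ccccc1)Oc1cc(OCc2ccccc2)c2c(c1)O[C@H](c1cc(OCc3ccccc3)c(OCc3ccccc3)c(OCc3ccccc3)c1)[C@H](O)C2 | intermediate
3 | 8-bromo-5,7,3',4',5'-penta-O-benzyl-(−)-epigallocatechin (2R,3R) | Brc1c(OCc2ccccc2)cc(OCc2ccccc2)c2c1O[C@H](c1cc(OCc3ccccc3)c(OCc3ccccc3)c(OCc3ccccc3)c1)[C@H](O)C2 | intermediate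
4 | 8-bromo-3,5,7,3',4',5'-hexa-O-benzyl-(−)-epigallocatechin (2R,3R) | Brc1c(OCc2ccccc2)cc(OCc2ccccc2)c2c1O[C@H](c1cc(OCc3ccccc3)c(OCc3ccccc3)c(OCc3ccccc3)c1)[C@H](OCc1ccccc1)C2 | intermediate
5 | 8-lithio-3,5,7,3',4',5'-hexa-O-benzyl-(−)-epigallocatechin (2R,3R) | [Li]c1c(OCc2ccccc2)cc(OCc2ccccc2)c2c1O[C@H](c1cc(OCc3ccccc3)c(OCc3ccccc3)c(OCc3ccccc3)c1)[C@H](OCc1ccccc1)C2 | intermediate
6 | 3,5,7,3',4',5'-hexa-O-benzyl-(−)-epigallocatechin-8-carbaldehyde (2R,3R) | O=Cc1c(OCc2ccccc2)cc(OCc2ccccc2)c2c1O[C@H](c1cc(OCc3ccccc3)c(OCc3ccccc3)c(OCc3ccccc3)c1)[C@H](OCc1ccccc1)C2 | intermediate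
7 | 8-ethynyl-3,5,7,3',4',5'-hexa-O-benzyl-(−)-epigallocatechin (2R,3R) | C#Cc1c(OCc2ccccc2)cc(OCc2ccccc2)c2c1O[C@H](c1cc(OCc3ccccc3)c(OCc3ccccc3)c(OCc3ccccc3)c1)[C@H](OCc1ccccc1)C2 | intermediate
8 | 4-hydroxybenzaldehyde | O=Cc1ccc(O)cc1 | starting material
9 | benzyl 4-formylphenyl carbonate | O=Cc1ccc(OC(=O)OCc2ccccc2)cc1 | intermediate
10 | benzyl 4-{(1S)-1-hydroxy-3-[(2R,3R)-3,5,7-tris(benzyloxy)-2-(3,4,5-tris(benzyloxy)phenyl)chroman-8-yl]prop-2-yn-1-yl}phenyl carbonate | O=C(OCc1ccccc1)Oc1ccc([C@H](O)C#Cc2c(OCc3ccccc3)cc(OCc3ccccc3)c3c2O[C@H](c2cc(OCc4ccccc4)c(OCc4ccccc4)c(OCc4ccccc4)c2)[C@H](OCc2ccccc2)C3)cc1 | intermediate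
11 | 3-benzyloxyphenol | Oc1cccc(OCc2ccccc2)c1 | starting material
12 | benzyl 4-{(1R)-1-[3-(benzyloxy)phenoxy]-3-[(2R,3R)-3,5,7-tris(benzyloxy)-2-(3,4,5-tris(benzyloxy)phenyl)chroman-8-yl]prop-2-yn-1-yl}phenyl carbonate (key-step precursor) | O=C(OCc1ccccc1)Oc1ccc([C@@H](Oc2cccc(OCc3ccccc3)c2)C#Cc2c(OCc3ccccc3)cc(OCc3ccccc3)c3c2O[C@H](c2cc(OCc4ccccc4)c(OCc4ccccc4)c(OCc4ccccc4)c2)[C@H](OCc2ccccc2)C3)cc1 | intermediate
13 | benzyl 4-{(2S)-7-(benzyloxy)-4-[(2R,3R)-3,5,7-tris(benzyloxy)-2-(3,4,5-tris(benzyloxy)phenyl)chroman-8-yl]-2H-chromen-2-yl}phenyl carbonate (key-step product) | O=C(OCc1ccccc1)Oc1ccc([C@@H]2C=C(c3c(OCc4ccccc4)cc(OCc4ccccc4)c4c3O[C@H](c3cc(OCc5ccccc5)c(OCc5ccccc5)c(OCc5ccccc5)c3)[C@H](OCc3ccccc3)C4)c3ccc(OCc4ccccc4)cc3O2)cc1 | intermediate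
14 | (2R,3R)-8-[(2S,4S)-7-hydroxy-2-(4-hydroxyphenyl)chroman-4-yl]-2-(3,4,5-trihydroxyphenyl)chromane-3,5,7-triol | Oc1ccc([C@@H]2C[C@H](c3c(O)cc(O)c4c3O[C@H](c3cc(O)c(O)c(O)c3)[C@H](O)C4)c3ccc(O)cc3O2)cc1 | target

Total step count: 10. Longest linear sequence: 9 (steps 1 to 5 and 7 to 10, from 1 to 14).

Steps most likely to fail

Step 9. The ether oxygens of ring D that flank the alkyne may capture the gold-activated triple bond, or traces of acid may ionise the C2–O bond and erode the configuration before ring A closes. The fallback replaces metal catalysis by an electrophile-induced cyclisation. It sets out from 12: I2 and NaHCO3 in MeNO2 at rt should trigger iodonium-mediated 6-endo-dig arylation by ring A to give the 3-iodo-4-aryl-2H-chromene F1, with C2 untouched. Any extra nuclear iodination is harmless because every C–I bond is cleaved later. F1 is then hydrogenated as in step 10 with NaOAc added (H2, Pd(OH)2/C, NaOAc, THF–MeOH), where hydrodeiodination, saturation of C3=C4 and debenzylation occur together. The route is rejoined at 14.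

Step 8. The alkoxyphosphonium intermediate is benzylic and conjugated through the alkyne with the electron-rich ring D, so it may ionise before the phenoxide attacks, leaking configuration or alkylating the phenol at carbon. The fallback forms the ether before ring D is attached. It sets out from 9: the zinc–ProPhenol addition of step 7, run with trimethylsilylacetylene, gives the silyl carbinol F2. Mitsunobu reaction of F2 with 11 (PPh3, DIAD, toluene), now at a centre not conjugated with ring D, gives the silyl propargyl ether F3. Protodesilylation with AgNO3 (10 mol %) in aqueous acetone gives the terminal propargyl ether F4. Sonogashira coupling of F4 with bromide 4 (Pd(PhCN)2Cl2, P(t-Bu)3, CuI, i-Pr2NH, dioxane, rt to 50 °C) rejoins the route at 12.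

Step 7. Facial discrimination may be insufficient, or turnover slow, when the hindered aryl acetylene is the limiting partner. The fallback sets the stereocentre by ketone reduction instead of C–C bond formation. It sets out from 7 and 9: the lithium acetylide of 7 (LiHMDS, THF, −78 °C, cold AcOH quench) adds to 9 without selectivity to give the carbinol epimer mixture F5. Dess–Martin periodinane with NaHCO3 in CH2Cl2 oxidises it to the ynone F6. Corey–Bakshi–Shibata reduction ((S)-Me-CBS oxazaborolidine, catecholborane, toluene, −78 °C) is expected to give 10, with the aryl group acting as the larger substituent; the antipodal catalyst is used if a trial run shows the reverse sense.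

Further compounds
F1 | step 9 | benzyl 4-{(2R)-7-(benzyloxy)-3-iodo-4-[(2R,3R)-3,5,7-tris(benzyloxy)-2-(3,4,5-tris(benzyloxy)phenyl)chroman-8-yl]-2H-chromen-2-yl}phenyl carbonate (same spatial arrangement at C2 as 13) | O=C(OCc1ccccc1)Oc1ccc([C@@H]2C(I)=C(c3c(OCc4ccccc4)cc(OCc4ccccc4)c4c3O[C@H](c3cc(OCc5ccccc5)c(OCc5ccccc5)c(OCc5ccccc5)c3)[C@H](OCc3ccccc3)C4)c3ccc(OCc4ccccc4)cc3O2)cc1
F2 | step 8 | benzyl 4-[(1S)-1-hydroxy-3-(trimethylsilyl)prop-2-yn-1-yl]phenyl carbonate | O=C(OCc1ccccc1)Oc1ccc([C@H](O)C#C[Si](C)(C)C)cc1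
F3 | step 8 | benzyl 4-{(1R)-1-[3-(benzyloxy)phenoxy]-3-(trimethylsilyl)prop-2-yn-1-yl}phenyl carbonate | O=C(OCc1ccccc1)Oc1ccc([C@@H](Oc2cccc(OCc3ccccc3)c2)C#C[Si](C)(C)C)cc1
F4 | step 8 | benzyl 4-{(1S)-1-[3-(benzyloxy)phenoxy]prop-2-yn-1-yl}phenyl carbonate (same spatial arrangement as F3) | O=C(OCc1ccccc1)Oc1ccc([C@@H](Oc2cccc(OCc3ccccc3)c2)C#C)cc1
F5 | step 7 | benzyl 4-{1-hydroxy-3-[(2R,3R)-3,5,7-tris(benzyloxy)-2-(3,4,5-tris(benzyloxy)phenyl)chroman-8-yl]prop-2-yn-1-yl}phenyl carbonate, mixture of carbinol epimers | O=C(OCc1ccccc1)Oc1ccc(C(O)C#Cc2c(OCc3ccccc3)cc(OCc3ccccc3)c3c2O[C@H](c2cc(OCc4ccccc4)c(OCc4ccccc4)c(OCc4ccccc4)c2)[C@H](OCc2ccccc2)C3)cc1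
F6 | step 7 | benzyl 4-{3-[(2R,3R)-3,5,7-tris(benzyloxy)-2-(3,4,5-tris(benzyloxy)phenyl)chroman-8-yl]prop-2-ynoyl}phenyl carbonate | O=C(OCc1ccccc1)Oc1ccc(C(=O)C#Cc2c(OCc3ccccc3)cc(OCc3ccccc3)c3c2O[C@H](c2cc(OCc4ccccc4)c(OCc4ccccc4)c(OCc4ccccc4)c2)[C@H](OCc2ccccc2)C3)cc1
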